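**Plan**
- Retrosynthesis: the dihydropyran is cut at C5–CH2 and C4–O (retro-oxa-Diels–Alder), then the CH2=C bond of the resulting oxadiene (retro-Knoevenagel). This gives (−)-β-caryophyllene, formaldehyde and isobutyrylfilicinic acid. The latter is cut at its two C–CH3 bonds and at the ring–acyl bond back to phloroglucinol.
- Forward: phloroglucinol is acylated and dearomatised by gem-dimethylation to the β-triketone ring. The pyran is closed last, in a one-pot three-component union onto the intact cyclobutane/nine-membered bicycle.
- Enabling feature: the one ring CH of the triketone that lies between two carbonyls becomes, with the carbon of formaldehyde, a 1-oxadiene. The strained trans C4=C5 double bond of the nine-membered ring is its 2π partner.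
- Stereochemistry: C1, C9 and the E-alkene geometry come from natural caryophyllene. C4 and C5 are set in the cycloaddition (suprafacial, outer-face addition), and the two facial diastereomers are separated.

Key step: step 3

Remark: locants C1, C4, C5, C8, C9 are caryophyllane numbers (C4 is the methyl- and oxygen-bearing carbon, C5 the adjacent CH). The target is (1R,4S,5R,9S). The triketones are written as one enol tautomer.

**Step 1**
Reactants: 1 phloroglucinol; 2 isobutyryl chloride
Product: 3 phlorisobutyrophenone
Conditions: AlCl3 (3.5 equiv), PhNO2/CH2Cl2, 0 °C to 45 °C; then ice/aq. HCl
Reagents that add atoms: none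
Why: Friedel–Crafts acylation of the symmetric, highly activated arene should give a single regioisomer, and the AlCl3-complexed aryl ketone is deactivated towards a second acylation; no stereocentre is formed.

**Step 2**
Reactants: 3 phlorisobutyrophenone
Product: 5 isobutyrylfilicinic acid, via 3-methylphlorisobutyrophenone 4 (not isolated)
Conditions: NaOMe (3.2 equiv), MeI (2.2 equiv), MeOH, 0 °C to rt; then aq. HCl
Reagents that add atoms: iodomethane, CI
Why: Dearomative double C-methylation of the acylphloroglucinol polyanion, in which the second methyl should enter the already methylated, more electron-rich carbon of 4 to give the gem-dimethyl dienone that cannot re-aromatise, while the acidic product is held as its unreactive enolate; the quaternary carbon carries two identical methyls, so no stereocentre is formed.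

**Step 3**
Reactants: 5 isobutyrylfilicinic acid; 6 formaldehyde (37 % aqueous); 7 (−)-β-caryophyllene
Product: 10 target cycloadduct, via hydroxymethyl aldol adduct 8 (not isolated), via 6-methylene oxadiene 9 (not isolated)
Conditions: 7 (4 equiv), 6 (3 equiv), ethylenediammonium diacetate (10 mol %), 1,4-dioxane, 80 °C, 5 added over 4 h; chromatography (AgNO3–SiO2 or HPLC) to remove the C4/C5 diastereomer and recover 7
Reagents that add atoms: none
Why: Knoevenagel condensation of 6 at C6 of 5, the only unsubstituted carbon between two carbonyls, should give through aldol adduct 8 and loss of water the 2-methylene-1,3-dione 9, whose CH2=C–C=O unit (a non-aromatic o-quinone-methide equivalent) is trapped as it forms by the C4=C5 alkene of 7 in an inverse-electron-demand oxa-[4+2] cycloaddition. The closest known reaction type is the domino Knoevenagel/hetero-Diels–Alder reaction of cyclic 1,3-dicarbonyl compounds with aldehydes and alkenes, including β-triketone or phloroglucinol, aldehyde and terpene combinations. The dihydropyran is closed in an intermolecular, concerted but asynchronous [4+2] cycloaddition that forms C5–CH2 and C4–O together, with oxygen going to the methyl-bearing C4 because that carbon best carries the positive charge that builds up as the C–C bond at the oxadiene CH2 leads. Addition is suprafacial on the E-alkene, so the C4 methyl and H-5 become trans, and only the outer face of the trans double bond can be reached, so the C4/C5 configuration relative to the untouched C1 and C9 follows from which alkene-flip conformer of 7 reacts: the conformer with the C4 methyl syn to H-1 (ββ) leads to the (4S,5R) target and the more populated conformer with that methyl syn to H-9 (βα) to the (4R,5S) diastereomer. The step needs facial, site and oxadiene-terminus selectivity: the facial choice is substrate-governed and not fully secured, so both diastereomers are expected, the target probably as the lesser one; reaction at C4=C5 and not at the C8 exocyclic methylene is secured by the strain and high HOMO of the trans-trisubstituted ring alkene; and the carbonyl next to CMe2 acts as the oxadiene oxygen because the other flanking oxygen is held in the hydrogen-bonded enol of the acyl-β-dicarbonyl unit. Slow addition of 5 to an excess of 6 and 7 keeps free triketone low, so that 9 is not consumed by Michael addition of a second molecule of 5.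

**Compound list**
1 | phloroglucinol (benzene-1,3,5-triol) | Oc1cc(O)cc(O)c1 | starting material
2 | isobutyryl chloride (2-methylpropanoyl chloride) | CC(C)C(Cl)=O | starting material
3 | phlorisobutyrophenone, 2-methyl-1-(2,4,6-trihydroxyphenyl)propan-1-one | CC(C)C(=O)c1c(O)cc(O)cc1O | intermediate
4 | 3-methylphlorisobutyrophenone, 2-methyl-1-(2,4,6-trihydroxy-3-methylphenyl)propan-1-one | CC(C)C(=O)c1c(O)cc(O)c(C)c1O | intermediate (not isolated)
5 | isobutyrylfilicinic acid, 3,5-dihydroxy-4,4-dimethyl-2-(2-methylpropanoyl)cyclohexa-2,5-dien-1-one | CC(C)C(=O)C1=C(O)C(C)(C)C(O)=CC1=O | intermediate
6 | formaldehyde (37 % aqueous solution) | C=O | starting material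
7 | (−)-β-caryophyllene, (1R,4E,9S)-4,11,11-trimethyl-8-methylidenebicyclo[7.2.0]undec-4-ene | C=C1CC/C=C(\C)CC[C@@H]2[C@@H]1CC2(C)C | starting material
8 | hydroxymethyl aldol adduct, 3,5-dihydroxy-6-(hydroxymethyl)-4,4-dimethyl-2-(2-methylpropanoyl)cyclohexa-2,5-dien-1-one | CC(C)C(=O)C1=C(O)C(C)(C)C(O)=C(CO)C1=O | intermediate (not isolated)
9 | 6-methylene oxadiene, 3-hydroxy-4,4-dimethyl-6-methylidene-2-(2-methylpropanoyl)cyclohex-2-ene-1,5-dione | C=C1C(=O)C(C)(C)C(=O)C(C(=O)C(C)C)=C1O | intermediate (not isolated)
10 | target: (1R,4S,5R,9S) cycloadduct, in which the enolised isobutyryl-triketone ring is fused through O–C4 and CH2–C5 as a dihydropyran to the bicyclo[7.2.0]undecane that keeps the C8 exocyclic methylene and the gem-dimethylcyclobutane | C=C1CC[C@@H]2CC3=C(O[C@@]2(C)CC[C@@H]2[C@@H]1CC2(C)C)C(C)(C)C(=O)C(C(=O)C(C)C)=C3O | target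

**Step count**
Total steps: 3. Longest linear sequence: 3 (1 → 3 → 5 → 10).

**Steps most likely to fail**

1. Step 3. The transient oxadiene may be intercepted by unreacted triketone (methylene-bridged dimer) or by itself faster than it is trapped by the alkene. The low facial discrimination between the two alkene-flip conformers also leaves the wanted diastereomer as the lesser share. Fallback, from 5: aminomethylation with dimethylmethyleneiminium iodide (MeCN, rt, then neutralisation) should give the isolable Mannich base 6-[(dimethylamino)methyl]isobutyrylfilicinic acid F1, freed of 5. Heating F1 with excess 7 (toluene, 100 °C, N2 sweep) should expel dimethylamine and release 9 slowly in the absence of any free triketone nucleophile. The route is rejoined at 10. The facial ratio stays substrate-governed, so the separation remains.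

2. Step 2. The number and site of C-methylations may be poorly controlled: entry of the second methyl at the other free ring carbon, a third methylation, or O-methylation. Fallback, from 3: exhaustive C-trimethylation (NaOMe 4 equiv, MeI 3.3 equiv, MeOH), in which both possible dimethyl intermediates converge, should give norflavesone F2. Its ring C-methyl already holds the future pyran CH2. Dehydrogenation of that CH–CH3 unit with TEMPO/Ag2O in the presence of excess 7 (toluene, rt to 50 °C) should generate the same oxadiene 9. The route is rejoined at 10 without 5 or 6.

3. Step 1. O-acylation and 2,4-diacylation may compete with mono-C-acylation, and the product is hard to free from nitrobenzene and aluminium salts. Fallback, from 1: Houben–Hoesch reaction with isobutyronitrile (ZnCl2, HCl gas, Et2O, 0 °C) should precipitate the ketiminium chloride F3, which is too deactivated to react twice. Hydrolysis in boiling water rejoins the route at 3.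

**Further compounds**
F1 | step 3 | Mannich base, 6-[(dimethylamino)methyl]-3,5-dihydroxy-4,4-dimethyl-2-(2-methylpropanoyl)cyclohexa-2,5-dien-1-one | CC(C)C(=O)C1=C(O)C(C)(C)C(O)=C(CN(C)C)C1=O
F2 | step 2 | norflavesone, 3,5-dihydroxy-4,4,6-trimethyl-2-(2-methylpropanoyl)cyclohexa-2,5-dien-1-one | CC(C)C(=O)C1=C(O)C(C)(C)C(O)=C(C)C1=O
F3 | step 1 | 2-methyl-1-(2,4,6-trihydroxyphenyl)propan-1-iminium chloride | CC(C)C(=[NH2+])c1c(O)cc(O)cc1O.[Cl-]
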